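Early on, the flask with more partner simply runs ahead: at 4.00 h the delta run stands at 12.2 % of target and the theta run at 4.9 %.

in all of them: solid substrate 0.28 M

|  | partner | remark | time |
|---|---|---|---|
| theta | 0.10 M | run made earlier |  |
| delta | 0.45 M | run made earlier |  |
| violet | 0.0800 M |  | 15 h |
| blue | 0.120 M |  | 15 h |
| red | 0.150 M |  | 15 h |
| ochre | 0.250 M |  | 15 h |
| teal | 0.400 M |  | 15 h |

| run | time / h | target / % |
|---|---|---|
| theta | 1.33 | 0.7 |
| theta | 4.00 | 4.9 |
| theta | 8.00 | 9.5 |
| theta | 10.0 | 15.4 |
| theta | 15.0 | 14.1 |
| delta | 1.33 | 2.1 |
| delta | 4.00 | 12.2 |
| delta | 8.00 | 22.4 |
| delta | 10.0 | 25.5 |
| delta | 15.0 | 28.1 |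

(readings scatter by 1 percentage point)

- solid substrate is a solid; its amount is given per volume of the solution
- the analysis behind the earlier runs scatters by 1 percentage point, standard deviation
- at the start none of the solid substrate is in solution
- "hardly changes" means that all values lie within two and a half points (for a concentration: within two and a half percent of the largest)

- amount of target at the end, in percent of the solid substrate charged for violet, blue, red, ochre, teal, in this order
- the shape of the row from first to last (rises, then falls / falls all the way / falls, then rises / hardly changes / rises all the way)

Later, two numbers refuse to go together. Theta flattens near 14.1 %, although its partner, taken one to one, allows 35.7 % of the solid substrate, so partner looks ample. Yet delta, with 4.50 times that partner, reaches 28.1 %, so partner plainly matters.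

We clear this by supposing that theta stands still for lack of partner, the limiting reagent, and that partner is also lost to something we do not see. Theta's last two readings average 14.7 %, which is 0.413 of target per partner charged. This is the yield on partner: target accumulated per partner charged, a ratio of amounts averaged over the whole of theta's run and read with theta's scatter, not a rate ratio that holds at each moment.

Delta gives 0.175 per partner charged, less than that yield, so something other than partner is holding delta, and we take it to be the solid substrate.

Our reckoning therefore takes the smaller of two ceilings: the yield on partner times partner over substrate, and delta's value. That gives violet 11.8 %, blue 17.7 % and red 22.1 %. The two ceilings cross at 0.191 M of partner, so ochre and teal lie close to delta's value and the row rises.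

The forecast gives 13.5 %, 16.3 %, 18 %, 22.5 % and 27 %, and it rises all the way, by its words “interpolate smoothly with the power law”.

The flask gives 11.2 %, 16.5 %, 20.1 %, 28.8 % and 29.3 %; the row rises all the way.

    solid substrate ⇌ starting material, rate k1*(cs1 - [starting material]) while solid is left; crystals form when [starting material] > cs1 (solubility = 0.240 M, k = 0.477 h⁻¹)
    2 starting material → self-condensation product (k = 0.00136 L mol⁻¹ h⁻¹)
    partner + tautomer → target (k = 2.56 L mol⁻¹ h⁻¹)
    starting material + partner → isomer of the product (k = 1.12 L mol⁻¹ h⁻¹)
    starting material ⇌ tautomer (K = 0.738, k = 0.184 h⁻¹)

At 15.0 h ochre still holds 11 % of its partner, and its value is not the ceiling we took it for. Applied to ochre, the yield on partner gives 36.9 % for the time when its partner has been used, and at 150 h, with 0.00575 % of that partner left, ochre holds 35.0 % of target.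

(All runs were computed with made-up constants; noise was put on by code.)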